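**Retrosynthetic overview**
1. Ester C–O bond: 15 ⇒ tetradecanoyl chloride 14 + alcohol 13, which is unmasked from TBS ether 12.
2. C7=C8 enone: 12 ⇒ epoxy aldehyde 10 + acetonylidene phosphorane 11 (E-selective Wittig).
3. Oxirane: 10 ⇒ epoxy alcohol 9 ⇒ allylic alcohol 8 (Katsuki–Sharpless epoxidation sets C5 and C6 together).
4. C6–C7 bond: 8 ⇒ ester 7 ⇒ enol triflate 6 (Pd carbonylation) ⇒ silylated actinol 4.
5. C3 carbinol: actinol 3 ⇒ levodione 2 ⇒ achiral ketoisophorone 1 (ene-reductase, then ketoreductase). Ring order: the carbocycle comes with 1, and the oxirane (step 7) is the only ring formed.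

Assumption: recombinant ene-reductase, ketoreductase and formate dehydrogenase preparations and the nicotinamide cofactor count as purchasable catalysts, and the acyl chain is read as tetradecanoyl (C14).

**Step 1**
Reactants: 1 ketoisophorone (2,6,6-trimethylcyclohex-2-ene-1,4-dione)
Product: 2 (6R)-levodione [(6R)-2,2,6-trimethylcyclohexane-1,4-dione]
Conditions: ene-reductase (flavin-dependent, Old Yellow Enzyme family), NAD+ (cat.), formate dehydrogenase, HCO2Na, KPi buffer pH 7.0, 30 °C; prompt MTBE extraction
Reagents that add atoms: none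
Why: This is an asymmetric bioreduction of an activated C=C bond, in which the reduced flavin delivers hydride and an active-site tyrosine delivers the proton in a net trans-addition on one enantioface, setting C6 as R (typically ≥95% ee) while formate dehydrogenase recycles NADH irreversibly.

**Step 2**
Reactants: 2 (6R)-levodione
Product: 3 (4R,6R)-actinol [(4R,6R)-4-hydroxy-2,2,6-trimethylcyclohexan-1-one]
Conditions: ketoreductase (NADH-dependent short-chain dehydrogenase/reductase of levodione-reductase type), NAD+ (cat.), formate dehydrogenase, HCO2Na, KPi buffer pH 7.0, 30 °C; recrystallisation (iPr2O/hexane)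
Reagents that add atoms: none
Why: In this ketoreductase-catalysed carbonyl reduction the enzyme accepts only the unhindered C4 ketone (C1 is flanked by CMe2 and CHMe) and transfers hydride to one face to give the 4R carbinol, and one recrystallisation brings 3 to >99% ee and de.

**Step 3**
Reactants: 3 (4R,6R)-actinol
Product: 4 (4R,6R)-4-(tert-butyldimethylsilyloxy)-2,2,6-trimethylcyclohexan-1-one
Conditions: TBSCl, imidazole, DMF, rt
Reagents that add atoms: tert-butyldimethylsilyl chloride, CC(C)(C)[Si](C)(C)Cl
Why: Imidazole-promoted silylation (Corey protocol) of the only hydroxyl group takes place at oxygen, so neither stereocentre is touched.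

**Step 4**
Reactants: 4 (4R,6R)-4-(tert-butyldimethylsilyloxy)-2,2,6-trimethylcyclohexan-1-one
Product: 6 (4R)-4-(tert-butyldimethylsilyloxy)-2,6,6-trimethylcyclohex-1-en-1-yl trifluoromethanesulfonate, via lithium enolate 5 (not isolated)
Conditions: LDA (commercial solution), THF, −78 to 0 °C; then PhNTf2, −78 °C to rt
Reagents that add atoms: N-phenylbis(trifluoromethanesulfonimide), O=S(=O)(N(c1ccccc1)S(=O)(=O)C(F)(F)F)C(F)(F)F
Why: In this enol triflate formation only C6 carries an α-hydrogen, so a single tetrasubstituted enolate forms and is O-sulfonylated, which erases the auxiliary C6 centre (any C6 epimer converges) and leaves the γ-silyloxy centre untouched because no β-elimination path exists.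

**Step 5**
Reactants: 6 enol triflate
Product: 7 methyl (4R)-4-(tert-butyldimethylsilyloxy)-2,6,6-trimethylcyclohex-1-ene-1-carboxylate
Conditions: Pd(OAc)2 (5 mol %), PPh3, CO (1 atm), MeOH, Et3N, DMF, 60 °C
Reagents that add atoms: carbon monoxide, [C-]#[O+]; methanol, CO
Why: Pd(0)-catalysed alkoxycarbonylation of a vinyl triflate (oxidative addition, CO insertion, methanolysis of the acyl-palladium) installs C7 regiospecifically at the former carbonyl carbon under conditions that leave the silyl ether intact.

**Step 6**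
Reactants: 7 methyl ester
Product: 8 [(4R)-4-(tert-butyldimethylsilyloxy)-2,6,6-trimethylcyclohex-1-en-1-yl]methanol
Conditions: DIBAL-H (2.5 equiv), CH2Cl2, −78 to 0 °C; Fieser work-up (H2O, aq NaOH)
Reagents that add atoms: none
Why: DIBAL-H reduces the hindered conjugated ester in a 1,2-sense to the primary allylic alcohol without attacking the tetrasubstituted alkene or the TBS ether.

**Step 7**
Reactants: 8 allylic alcohol
Product: 9 [(1R,4S,6R)-4-(tert-butyldimethylsilyloxy)-2,2,6-trimethyl-7-oxabicyclo[4.1.0]heptan-1-yl]methanol (oxirane O trans to OTBS)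
Conditions: Ti(OiPr)4 (20 mol %), D-(−)-diethyl tartrate [(S,S), 26 mol %], t-BuOOH (2 equiv, in decane), 4 Å MS, CH2Cl2, −20 °C
Reagents that add atoms: tert-butyl hydroperoxide, CC(C)(C)OO
Why: In this Katsuki–Sharpless asymmetric epoxidation the Ti–(S,S)-tartrate complex binds the primary allylic alcohol and delivers oxygen to the enantioface opposite to the one chosen by L-(+)-tartrate (which gives 2S-epoxides such as (2S,3S)-epoxygeraniol), and here that is the face anti to the C3 silyloxy group, so C5 (R) and C6 are set together by one syn-addition under catalyst control.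

**Step 8**
Reactants: 9 epoxy alcohol
Product: 10 (1S,4S,6R)-4-(tert-butyldimethylsilyloxy)-2,2,6-trimethyl-7-oxabicyclo[4.1.0]heptane-1-carbaldehyde
Conditions: TPAP (5 mol %), NMO (1.5 equiv), 4 Å MS, CH2Cl2, rt
Reagents that add atoms: none
Why: Ley–Griffith oxidation is neutral and anhydrous, so it stops at the aldehyde, spares the acid-labile tetrasubstituted oxirane, and cannot epimerise an aldehyde that has no α-hydrogen.

**Step 9**
Reactants: 10 epoxy aldehyde; 11 1-(triphenylphosphoranylidene)propan-2-one
Product: 12 (E)-4-[(1S,4S,6R)-4-(tert-butyldimethylsilyloxy)-2,2,6-trimethyl-7-oxabicyclo[4.1.0]heptan-1-yl]but-3-en-2-one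
Conditions: 11 (3 equiv), toluene, 90 °C
Reagents that add atoms: 1-(triphenylphosphoranylidene)propan-2-one (11), CC(=O)C=P(c1ccccc1)(c1ccccc1)c1ccccc1
Why: Wittig olefination with a stabilised, salt-free ylide gives the E-enone under neutral conditions, because the α-oxygen activates the hindered non-enolisable aldehyde and no free alkoxide is formed that could trigger a Payne rearrangement.

**Step 10**
Reactants: 12 TBS-protected epoxy enone
Product: 13 (E)-4-[(1S,4S,6R)-4-hydroxy-2,2,6-trimethyl-7-oxabicyclo[4.1.0]heptan-1-yl]but-3-en-2-one [(3S,5R,6S)-5,6-epoxy-3-hydroxy-5,6-dihydro-β-ionone]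
Conditions: TBAF (1.2 equiv), THF, 0 °C to rt
Reagents that add atoms: none
Why: Fluoride-mediated desilylation cleaves only the Si–O bond, avoids the acid that would open or rearrange the oxirane, and the quaternary C6 offers no vinylogous elimination path.

**Step 11**
Reactants: 13 hydroxy epoxy enone; 14 tetradecanoyl (myristoyl) chloride
Product: 15 target, (1R,3S,6S)-1,5,5-trimethyl-6-[(1E)-3-oxobut-1-en-1-yl]-7-oxabicyclo[4.1.0]heptan-3-yl tetradecanoate [(3S,5R,6S)-5,6-epoxy-3-hydroxy-5,6-dihydro-β-ionone 3-O-tetradecanoate]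
Conditions: 14 (1.2 equiv), Et3N, DMAP (10 mol %), CH2Cl2, 0 °C to rt
Reagents that add atoms: tetradecanoyl chloride (14), CCCCCCCCCCCCCC(=O)Cl
Why: DMAP-catalysed O-acylation of the unhindered secondary alcohol occurs at oxygen with retention at C3, and the amine keeps the medium basic so the oxirane survives.

**Compound list**
1 | ketoisophorone (2,6,6-trimethylcyclohex-2-ene-1,4-dione) | CC1=CC(=O)CC(C)(C)C1=O | starting material
2 | (6R)-levodione | C[C@@H]1CC(=O)CC(C)(C)C1=O | intermediate
3 | (4R,6R)-actinol | C[C@@H]1C[C@@H](O)CC(C)(C)C1=O | intermediate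
4 | (4R,6R)-4-(tert-butyldimethylsilyloxy)-2,2,6-trimethylcyclohexan-1-one | C[C@@H]1C[C@@H](O[Si](C)(C)C(C)(C)C)CC(C)(C)C1=O | intermediate
5 | lithium (4R)-4-(tert-butyldimethylsilyloxy)-2,6,6-trimethylcyclohex-1-en-1-olate (not isolated) | [Li+].[O-]C1=C(C)C[C@@H](O[Si](C)(C)C(C)(C)C)CC1(C)C | intermediate
6 | (4R)-4-(tert-butyldimethylsilyloxy)-2,6,6-trimethylcyclohex-1-en-1-yl trifluoromethanesulfonate | FC(F)(F)S(=O)(=O)OC1=C(C)C[C@@H](O[Si](C)(C)C(C)(C)C)CC1(C)C | intermediate
7 | methyl (4R)-4-(tert-butyldimethylsilyloxy)-2,6,6-trimethylcyclohex-1-ene-1-carboxylate | COC(=O)C1=C(C)C[C@@H](O[Si](C)(C)C(C)(C)C)CC1(C)C | intermediate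
8 | [(4R)-4-(tert-butyldimethylsilyloxy)-2,6,6-trimethylcyclohex-1-en-1-yl]methanol | OCC1=C(C)C[C@@H](O[Si](C)(C)C(C)(C)C)CC1(C)C | intermediate
9 | [(1R,4S,6R)-4-(tert-butyldimethylsilyloxy)-2,2,6-trimethyl-7-oxabicyclo[4.1.0]heptan-1-yl]methanol | CC(C)(C)[Si](C)(C)O[C@H]1CC(C)(C)[C@]2(CO)O[C@]2(C)C1 | intermediate
10 | (1S,4S,6R)-4-(tert-butyldimethylsilyloxy)-2,2,6-trimethyl-7-oxabicyclo[4.1.0]heptane-1-carbaldehyde | CC(C)(C)[Si](C)(C)O[C@H]1CC(C)(C)[C@]2(C=O)O[C@]2(C)C1 | intermediate
11 | 1-(triphenylphosphoranylidene)propan-2-one | CC(=O)C=P(c1ccccc1)(c1ccccc1)c1ccccc1 | starting material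
12 | (E)-4-[(1S,4S,6R)-4-(tert-butyldimethylsilyloxy)-2,2,6-trimethyl-7-oxabicyclo[4.1.0]heptan-1-yl]but-3-en-2-one | CC(C)(C)[Si](C)(C)O[C@H]1CC(C)(C)[C@]2(/C=C/C(C)=O)O[C@]2(C)C1 | intermediate
13 | (E)-4-[(1S,4S,6R)-4-hydroxy-2,2,6-trimethyl-7-oxabicyclo[4.1.0]heptan-1-yl]but-3-en-2-one | O[C@H]1CC(C)(C)[C@]2(/C=C/C(C)=O)O[C@]2(C)C1 | intermediate
14 | tetradecanoyl (myristoyl) chloride | CCCCCCCCCCCCCC(=O)Cl | starting material
15 | (3S,5R,6S)-5,6-epoxy-3-hydroxy-5,6-dihydro-β-ionone 3-O-tetradecanoate | CCCCCCCCCCCCCC(=O)O[C@H]1CC(C)(C)[C@]2(/C=C/C(C)=O)O[C@]2(C)C1 | target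

**Totals**
Total step count: 11. Longest linear sequence: 11 steps (1 → 15).

**Three steps most likely to fail**

Step 7 is the first risk. The alkene is tetrasubstituted and flanked by a quaternary carbon, so the catalytic epoxidation may be slow or give less than full facial control, and titanium can open the product. The fallback sets out from 8 and comes back at 9. It gives up catalyst control for substrate control plus separation. Compound 8 is epoxidised with mCPBA buffered by NaHCO3 in CH2Cl2 at 0 °C. This gives 9 together with its syn diastereomer [(1S,4S,6S)-4-(tert-butyldimethylsilyloxy)-2,2,6-trimethyl-7-oxabicyclo[4.1.0]heptan-1-yl]methanol F1. The two are separated on silica, assigned by NOE and by rotation, and only 9 is carried on.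

Step 9 is the second risk. The aldehyde carbon hangs on a quaternary centre between two further quaternary carbons, so the weakly nucleophilic keto-ylide may react sluggishly. The fallback sets out from 10 and comes back at 12. It replaces olefination by aldol addition and elimination. The small lithium enolate of acetone (LDA, acetone, THF, −78 °C) adds to 10 to give the aldol 4-hydroxy-4-[(1R,4S,6R)-4-(tert-butyldimethylsilyloxy)-2,2,6-trimethyl-7-oxabicyclo[4.1.0]heptan-1-yl]butan-2-one F2 as a mixture of carbinol epimers. This is converted with MsCl/Et3N/DMAP into the mesylate 4-oxo-1-[(1R,4S,6R)-4-(tert-butyldimethylsilyloxy)-2,2,6-trimethyl-7-oxabicyclo[4.1.0]heptan-1-yl]butan-2-yl methanesulfonate F3. Treatment with DBU then brings about E1cB elimination to the E-enone 12.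

Step 2 is the third risk. A ketoreductase with the right regio- and stereopreference has to be found, and any erosion at C4 ends up as the wrong enantiomeric series once C6 is erased in step 4. The fallback sets out from 2 and comes back at 3. It replaces enzyme control by substrate control. Hydrogenation of 2 over Raney nickel (H2, MeOH, rt) reduces only the unhindered C4 ketone, roughly 4:1 in favour of 3. The minor epimer (4S,6R)-4-hydroxy-2,2,6-trimethylcyclohexan-1-one F4 is removed completely by crystallisation or chromatography before silylation.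

**Further compounds**
F1 | step 7 | [(1S,4S,6S)-4-(tert-butyldimethylsilyloxy)-2,2,6-trimethyl-7-oxabicyclo[4.1.0]heptan-1-yl]methanol | CC(C)(C)[Si](C)(C)O[C@H]1CC(C)(C)[C@@]2(CO)O[C@@]2(C)C1
F2 | step 9 | 4-hydroxy-4-[(1R,4S,6R)-4-(tert-butyldimethylsilyloxy)-2,2,6-trimethyl-7-oxabicyclo[4.1.0]heptan-1-yl]butan-2-one (carbinol epimers) | CC(C)(C)[Si](C)(C)O[C@H]1CC(C)(C)[C@]2(C(O)CC(C)=O)O[C@]2(C)C1
F3 | step 9 | 4-oxo-1-[(1R,4S,6R)-4-(tert-butyldimethylsilyloxy)-2,2,6-trimethyl-7-oxabicyclo[4.1.0]heptan-1-yl]butan-2-yl methanesulfonate (epimers) | CC(C)(C)[Si](C)(C)O[C@H]1CC(C)(C)[C@]2(C(CC(C)=O)OS(C)(=O)=O)O[C@]2(C)C1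
F4 | step 2 | (4S,6R)-4-hydroxy-2,2,6-trimethylcyclohexan-1-one | C[C@@H]1C[C@H](O)CC(C)(C)C1=O
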